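The meeting had 4 questions before it, 2 for each of the flasks blue and grey, and one earlier run, ash, to answer them from.

| flask | substrate | gas phase | remark | time |
|---|---|---|---|---|
| ash | 0.050 M | 11 mM (held) | run made earlier |  |
| blue | 0.10 M | 11 mM (held) |  | 40 h |
| grey | 0.10 M | 11 mM (held) |  | 15 h |

ash run (percent of the substrate charged)

| time / h | substrate / % | target / % | side product / % |
|---|---|---|---|
| 0.833 | 98.0 | 2.7 | 0.3 |
| 1.50 | 93.8 | 3.6 | 1.8 |
| 2.50 | 90.0 | 8.5 | 2.4 |
| 3.00 | 86.9 | 10.1 | 3.6 |

(each reading ± 0.5 percentage points)

1. which of these there is most of at the end, counted by the substrate in it, blue (target / substrate / side product)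
2. which of these there is most of at the end, counted by the substrate in it, grey (target / substrate / side product)
3. the largest of these amounts at the end, in percent of the substrate charged, blue
4. the largest of these amounts at the end, in percent of the substrate charged, grey

- at the start none of the gas phase is in solution

Ruth opened with the ash run. Substrate stood at 86.9 % after 3.00 h, and she took this as a loss of a constant fraction per hour (pseudo-first-order, with the gas phase held), which gives 0.0468 h⁻¹. Tomas added the last product readings of that run: target held 73.7 % of the two products together, and he took that share to hold for the substrate lost later. Side product held the remaining 26.3 %, less than target, so he saw the contest as one between substrate and target.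

The chair asked for one number that would name the leader. Ruth offered the crossing time, the time at which the substrate left equals the target made. Setting the two equal puts substrate at 42.4 % of the charge, which it reaches at 18.3 h.

Grey's 15 h is shorter than that, so she put substrate first in grey, at 49.6 %. Blue's 40 h is longer, so she put target first in blue, at 62.4 %. Tomas objected that blue and grey carry twice the substrate of ash, so carrying the crossing time over to them rests on the loss being first order.

The forecast named target for blue at 62 % and substrate for grey at 52 %, more than the meeting's figure for grey, and warned that “four points over 13% conversion cannot fix the order”.

Blue ends with target largest, at 67.9 %, and grey with substrate largest, at 47.8 %.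

    2 dissolved gas → self-condensation product (k = 0.00580 M⁻¹ s⁻¹)
    substrate → side product (k = 3.20 × 10⁻⁶ s⁻¹)
    substrate + dissolved gas → target (k = 0.00150 M⁻¹ s⁻¹)
    gas phase ⇌ dissolved gas, rate k4*(csat - [dissolved gas]) (kL = 3.60 × 10⁻⁴ s⁻¹)

Substrate and target stand equal in grey's charge at 16.9 h, against the reckoned 18.3 h, with grey's 15 h before both and blue's 40 h after both. The neighbouring flask is grey read later, at 25 h, with all amounts held. That time is longer than the reckoned crossing, so the same reckoning puts target first, at 50.8 %, with substrate down to 31.0 %. In that neighbour the largest is target, at 55.4 %, with substrate at 28.0 %.

The earlier runs and the new flask were generated by integration with made-up constants, and the scatter is random.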